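The route rests on opening both rings at once: the ring-fusion bond C5–C10 and the C8–C9 bond of cyclohexene ring B are made together. With the C7=C8 olefin temporarily at C6=C7, ring B, whose formyl-bearing C9 sits next to quaternary C10, is the adduct of a C5–C8 dienoate and a C9=C10 enal. The key step is an intramolecular Diels–Alder reaction of an acyclic trienal in which the C1–C4 chain (C1 carbinol, C3 chloride, quaternary C4, all pre-set) is the tether; it closes rings A and B and sets C5, C9 and C10. C1 is carried as the equatorial epimer and corrected later by oxidation and axial-selective reduction.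

Key step: step 9

Remark on numbering: all intermediates carry the locants of the target decalin (C1–C10 ring atoms, C11 = formyl carbon on C9, C12 = formyl carbon on C8); β is the face of the C10 methyl group.
Assumption: compounds 1, 2, 6 and 9 are purchased; the 1α-hydroxy dialdehyde may equilibrate with its C11 hemiacetal, and the open form is drawn.
Remark on catalyst sense: the TRIP enantiomer in step 5 is the one expected to deliver the allyl unit to the Si face of aldehyde 5; if the sense proves opposite, the other enantiomer is used.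

Step 1
Reactants: 1 (E)-4,4-dimethoxy-2-methylbut-2-enal; 2 (S)-3-acetyl-4-benzyl-1,3-thiazolidine-2-thione
Product: 3 (S)-4-benzyl-3-[(3R,4E)-3-hydroxy-6,6-dimethoxy-4-methylhex-4-enoyl]-1,3-thiazolidine-2-thione
Conditions: 2, TiCl4, i-Pr2NEt, CH2Cl2, −78 °C; then 1, −78 °C
Reagents that add atoms: none
Why: Auxiliary-controlled titanium enolate acetate aldol addition, in which the aldehyde should approach the thione-chelated chair enolate on the face opposite the benzyl group and set C1 as (R), while the dimethyl acetal stays inert without a second Lewis acid.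

Step 2
Reactants: 3 aldol adduct
Product: 4 (S)-4-benzyl-3-[(3R,4E)-3-(tert-butyldimethylsilyloxy)-6,6-dimethoxy-4-methylhex-4-enoyl]-1,3-thiazolidine-2-thione
Conditions: TBSOTf, 2,6-lutidine, CH2Cl2, −78 °C
Reagents that add atoms: tert-butyldimethylsilyl triflate, CC(C)(C)[Si](C)(C)OS(=O)(=O)C(F)(F)F
Why: Silyl ether formation at low temperature, where O-silylation should be much faster than acetal activation; no stereocenter is touched.

Step 3
Reactants: 4 silyl ether
Product: 5 (3R,4E)-3-(tert-butyldimethylsilyloxy)-6,6-dimethoxy-4-methylhex-4-enal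
Conditions: i-Bu2AlH (1.2 equiv), CH2Cl2, −78 °C
Reagents that add atoms: none
Why: Partial hydride reduction of the activated N-acyl thiazolidinethione, whose aluminium hemiaminal should collapse to the aldehyde only on work-up and release the auxiliary.

Step 4
Reactants: 6 geranyl acetate [(2E)-3,7-dimethylocta-2,6-dienyl acetate]
Product: 7 geranyl pinacolboronate [2-[(2E)-3,7-dimethylocta-2,6-dienyl]-4,4,5,5-tetramethyl-1,3,2-dioxaborolane]
Conditions: B2pin2, Pd2(dba)3 (2.5 mol %), DMSO, 50 °C
Reagents that add atoms: bis(pinacolato)diboron, CC1(C)OB(OC1(C)C)B1OC(C)(C)C(C)(C)O1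
Why: Palladium-catalysed allylic borylation (Miyaura type) through a π-allyl complex, which should give the linear boronate with the E geometry retained.

Step 5
Reactants: 5 aldehyde; 7 geranyl pinacolboronate
Product: 8 (2E,4R,6R,7S)-4-(tert-butyldimethylsilyloxy)-7-ethenyl-1,1-dimethoxy-3,7,11-trimethyldodeca-2,10-dien-6-ol (C1 R, C3 R, C4 S in target numbering)
Conditions: (S)-TRIP [(S)-3,3'-bis(2,4,6-triisopropylphenyl)-1,1'-binaphthyl-2,2'-diyl hydrogen phosphate] (10 mol %), 4 Å MS, toluene, −30 °C → rt; aq. NaHCO3 work-up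
Reagents that add atoms: none
Why: Chiral phosphoric acid-catalysed allylboration through a closed chair transition state, in which the E-boronate places the homoprenyl chain pseudo-equatorial so that the new quaternary C4 carries its methyl syn to the new hydroxyl (4S), and the catalyst should direct attack to the Si face of the aldehyde (3R).

Step 6
Reactants: 8 homoallylic alcohol; 9 methyl (E)-3-iodoprop-2-enoate
Product: 10 methyl (2E,4E,6S,7R,9R,10E)-9-(tert-butyldimethylsilyloxy)-7-hydroxy-12,12-dimethoxy-6,10-dimethyl-6-(4-methylpent-3-enyl)dodeca-2,4,10-trienoate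
Conditions: Pd(OAc)2 (5 mol %), K2CO3, Bu4NCl, DMF, 50 °C
Reagents that add atoms: none
Why: Heck reaction of the vinyl group on quaternary C4, where carbopalladation at the terminal carbon and β-hydride elimination (possible only toward the new bond) should give the E,E-dienoate with the iodide geometry retained.

Step 7
Reactants: 10 hydroxy dienoate
Product: 11 methyl (2E,4E,6S,7S,9R,10E)-9-(tert-butyldimethylsilyloxy)-7-chloro-12,12-dimethoxy-6,10-dimethyl-6-(4-methylpent-3-enyl)dodeca-2,4,10-trienoate
Conditions: PPh3, CCl4, 2,6-lutidine (0.2 equiv), MeCN, 60 °C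
Reagents that add atoms: tetrachloromethane, ClC(Cl)(Cl)Cl
Why: Appel reaction, in which chloride displaces the alkoxyphosphonium group by SN2 with inversion to set C3 as (S); heating is needed at this neopentyl-type carbinol, C4 offers no β-hydrogen and the electron-poor diene is a poor neighbouring group.

Step 8
Reactants: 11 chloro silyl ether acetal
Product: 12 methyl (2E,4E,6S,7S,9R,10E)-7-chloro-9-hydroxy-6,10-dimethyl-6-(4-methylpent-3-enyl)-12-oxododeca-2,4,10-trienoate
Conditions: HF (48 % aq.), MeCN, 0 °C → rt
Reagents that add atoms: water, O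
Why: Acid hydrolysis of the allylic dimethyl acetal and fluoride cleavage of the allylic silyl ether in one operation, which should leave the E-enal, the chloride and the dienoate untouched.

Step 9
Reactants: 12 hydroxy trienal
Product: 13 trans-fused adduct: methyl 3β-chloro-9β-formyl-1β-hydroxy-4β,10β-dimethyl-4α-(4-methylpent-3-enyl)-5α-H-decal-6-ene-8β-carboxylate
Conditions: Me2AlCl (2.2 equiv), CH2Cl2, −78 → −20 °C
Reagents that add atoms: none
Why: Concerted, asynchronous intramolecular [4+2] cycloaddition in which the Me2AlCl-complexed (E)-enal C9=C10 adds across the (E,E)-diene C5–C8, forming C5–C10 and C8–C9 together; the closest known reaction type is the Lewis acid-promoted type 1 intramolecular Diels–Alder reaction of (E,E,E)-deca-1,7,9-trienes with a terminal formyl group. Ring A closes as a six-membered carbocycle through the C1–C4 tether folded as a chair with C5–C10 as the last ring bond (fused mode), and ring B is the cyclohexene formed by the cycloaddition itself. The trans ring fusion (C5 H α, C10 methyl β) follows from the endo transition state with the complexed formyl group under the diene, C9 (formyl β, cis to the C10 methyl) is fixed by suprafacial addition to the E-enal, and C8 (ester β) by the E,E-diene. The face of addition is set by the tether: in the reactive chair the C1 oxygen (as aluminium alkoxide), the C3 chlorine and the homoprenyl chain on C4 are all equatorial and the C1–O bond lies anti to the forming C5–C10 bond, whereas the other face would need all three axial with a syn-axial O/Cl contact. The step needs endo over exo selectivity and one diene face; regiochemistry is fixed by the tether, and the two trisubstituted side-chain alkenes are unactivated and should not compete.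

Step 10
Reactants: 13 Diels–Alder adduct
Product: 15 cis-fused Δ6 γ-lactone (carbonyl C12 on C8β; O–C11H2 on C9β) with 1β-OH, via hydroxymethyl ester 14 (not isolated)
Conditions: NaBH4, MeOH, 0 °C → rt
Reagents that add atoms: none
Why: Chemoselective borohydride reduction of the aldehyde (also through its lactol form) over the ester, after which the C11 alkoxide should acylate on the cis 8β-ester (lactonisation), so that C9 no longer carries an epimerisable formyl group.

Step 11
Reactants: 15 hydroxy lactone
Product: 16 1-oxo Δ6 γ-lactone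
Conditions: Dess–Martin periodinane, CH2Cl2, 0 °C → rt
Reagents that add atoms: none
Why: Dess–Martin oxidation of the hindered secondary alcohol under non-basic conditions, chosen so that the resulting β-chloro ketone does not eliminate HCl; the ketone is used directly.

Step 12
Reactants: 16 keto lactone
Product: 18 1α-(tert-butyldimethylsilyloxy) Δ6 γ-lactone, via lithium alkoxide 17 (not isolated)
Conditions: LiBH(s-Bu)3 (L-Selectride), THF, −78 °C; then TBSOTf, −78 → 0 °C
Reagents that add atoms: tert-butyldimethylsilyl triflate, CC(C)(C)[Si](C)(C)OS(=O)(=O)C(F)(F)F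
Why: Ketone reduction by a bulky trialkylborohydride, which should attack along the equatorial (β) trajectory because the axial α path is blocked by the syn-axial hydrogens on C3, C5 and C9, giving the axial 1α-alkoxide (1S) that is silylated in the same flask; the saturated lactone and the chloride should survive at −78 °C.

Step 13
Reactants: 18 Δ6 lactone
Product: 19 Δ7 butenolide (C7=C8 conjugated with the C12 lactone carbonyl), 1α-OTBS
Conditions: DBU, CH2Cl2, rt
Reagents that add atoms: none
Why: Base-mediated olefin isomerisation through the lactone dienolate, which should move the double bond into conjugation and erase the C8 stereocenter, while C9 is not acidic and the equatorial chloride has no anti-periplanar hydrogen.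

Step 14
Reactants: 19 butenolide
Product: 20 Δ7-11,12-diol, 1α-OTBS
Conditions: i-Bu2AlH (4 equiv), CH2Cl2, −78 → 0 °C
Reagents that add atoms: none
Why: 1,2-Reduction of the α,β-unsaturated lactone by an aluminium hydride, which should give the allylic/primary diol without touching the olefin or the chloride.

Step 15
Reactants: 20 ene-diol
Product: 21 Δ7-11,12-dial, 1α-OTBS
Conditions: (COCl)2, DMSO, CH2Cl2, −78 °C; then Et3N, −78 → −30 °C
Reagents that add atoms: none
Why: Swern oxidation, in which both primary alcohols are activated before any aldehyde is released, so that lactol and lactone formation is avoided and the 9β-formyl group should not epimerise at low temperature.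

Step 16
Reactants: 21 silyloxy dialdehyde
Product: 22 target, 3β-chloro-1α-hydroxy ene-dial
Conditions: HF (48 % aq.), MeCN, 0 °C
Reagents that add atoms: none
Why: Fluoride-mediated desilylation under acidic, non-basic conditions, chosen because the 9β-formyl group is base-sensitive.

Compound list
1 | (E)-4,4-dimethoxy-2-methylbut-2-enal | O=C/C(C)=C/C(OC)OC | starting material
2 | (S)-3-acetyl-4-benzyl-1,3-thiazolidine-2-thione | CC(=O)N1[C@@H](Cc2ccccc2)CSC1=S | starting material
3 | (S)-4-benzyl-3-[(3R,4E)-3-hydroxy-6,6-dimethoxy-4-methylhex-4-enoyl]-1,3-thiazolidine-2-thione | O=C(C[C@@H](O)/C(C)=C/C(OC)OC)N1[C@@H](Cc2ccccc2)CSC1=S | intermediate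
4 | TBS ether of 3 | O=C(C[C@@H](O[Si](C)(C)C(C)(C)C)/C(C)=C/C(OC)OC)N1[C@@H](Cc2ccccc2)CSC1=S | intermediate
5 | (3R,4E)-3-(tert-butyldimethylsilyloxy)-6,6-dimethoxy-4-methylhex-4-enal | O=CC[C@@H](O[Si](C)(C)C(C)(C)C)/C(C)=C/C(OC)OC | intermediate
6 | geranyl acetate | CC(C)=CCC/C(C)=C/COC(C)=O | starting material
7 | geranyl pinacolboronate | CC(C)=CCC/C(C)=C/CB1OC(C)(C)C(C)(C)O1 | intermediate
8 | (2E,4R,6R,7S)-4-(tert-butyldimethylsilyloxy)-7-ethenyl-1,1-dimethoxy-3,7,11-trimethyldodeca-2,10-dien-6-ol | CC(C)=CCC[C@](C=C)(C)[C@H](O)C[C@@H](O[Si](C)(C)C(C)(C)C)/C(C)=C/C(OC)OC | intermediate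
9 | methyl (E)-3-iodoprop-2-enoate | COC(=O)/C=C/I | starting material
10 | methyl (2E,4E,6S,7R,9R,10E)-9-(tert-butyldimethylsilyloxy)-7-hydroxy-12,12-dimethoxy-6,10-dimethyl-6-(4-methylpent-3-enyl)dodeca-2,4,10-trienoate | CC(C)=CCC[C@](/C=C/C=C/C(=O)OC)(C)[C@H](O)C[C@@H](O[Si](C)(C)C(C)(C)C)/C(C)=C/C(OC)OC | intermediate
11 | methyl (2E,4E,6S,7S,9R,10E)-9-(tert-butyldimethylsilyloxy)-7-chloro-12,12-dimethoxy-6,10-dimethyl-6-(4-methylpent-3-enyl)dodeca-2,4,10-trienoate | CC(C)=CCC[C@](/C=C/C=C/C(=O)OC)(C)[C@@H](Cl)C[C@@H](O[Si](C)(C)C(C)(C)C)/C(C)=C/C(OC)OC | intermediate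
12 | methyl (2E,4E,6S,7S,9R,10E)-7-chloro-9-hydroxy-6,10-dimethyl-6-(4-methylpent-3-enyl)-12-oxododeca-2,4,10-trienoate | CC(C)=CCC[C@](/C=C/C=C/C(=O)OC)(C)[C@@H](Cl)C[C@@H](O)/C(C)=C/C=O | intermediate
13 | trans-fused adduct, methyl 3β-chloro-9β-formyl-1β-hydroxy-4β,10β-dimethyl-4α-(4-methylpent-3-enyl)-5α-H-decal-6-ene-8β-carboxylate | CC(C)=CCC[C@]1(C)[C@@H](Cl)C[C@@H](O)[C@]2(C)[C@@H](C=O)[C@@H](C(=O)OC)C=C[C@@H]12 | intermediate
14 | 9β-hydroxymethyl ester from 13 (1β,11-diol) | CC(C)=CCC[C@]1(C)[C@@H](Cl)C[C@@H](O)[C@]2(C)[C@@H](CO)[C@@H](C(=O)OC)C=C[C@@H]12 | intermediate (not isolated)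
15 | cis-fused Δ6 γ-lactone, 1β-OH | CC(C)=CCC[C@]1(C)[C@@H](Cl)C[C@@H](O)[C@]2(C)[C@H]3COC(=O)[C@H]3C=C[C@@H]12 | intermediate
16 | 1-oxo Δ6 γ-lactone | CC(C)=CCC[C@]1(C)[C@@H](Cl)CC(=O)[C@]2(C)[C@H]3COC(=O)[C@H]3C=C[C@@H]12 | intermediate
17 | lithium 1α-alkoxide of the Δ6 γ-lactone | CC(C)=CCC[C@]1(C)[C@@H](Cl)C[C@H]([O-])[C@]2(C)[C@H]3COC(=O)[C@H]3C=C[C@@H]12.[Li+] | intermediate (not isolated)
18 | 1α-(tert-butyldimethylsilyloxy) Δ6 γ-lactone | CC(C)=CCC[C@]1(C)[C@@H](Cl)C[C@H](O[Si](C)(C)C(C)(C)C)[C@]2(C)[C@H]3COC(=O)[C@H]3C=C[C@@H]12 | intermediate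
19 | Δ7 butenolide, 1α-OTBS | CC(C)=CCC[C@]1(C)[C@@H](Cl)C[C@H](O[Si](C)(C)C(C)(C)C)[C@]2(C)[C@H]3COC(=O)C3=CC[C@@H]12 | intermediate
20 | Δ7-11,12-diol, 1α-OTBS | CC(C)=CCC[C@]1(C)[C@@H](Cl)C[C@H](O[Si](C)(C)C(C)(C)C)[C@]2(C)[C@@H](CO)C(CO)=CC[C@@H]12 | intermediate
21 | Δ7-11,12-dial, 1α-OTBS | CC(C)=CCC[C@]1(C)[C@@H](Cl)C[C@H](O[Si](C)(C)C(C)(C)C)[C@]2(C)[C@@H](C=O)C(C=O)=CC[C@@H]12 | intermediate
22 | target, 3β-chloro-1α-hydroxy-4β,10β-dimethyl-4α-(4-methylpent-3-enyl)-5α-H-decal-7-ene-8,9β-dicarbaldehyde | CC(C)=CCC[C@]1(C)[C@@H](Cl)C[C@H](O)[C@]2(C)[C@@H](C=O)C(C=O)=CC[C@@H]12 | target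

Total step count: 16. Longest linear sequence: 15 steps (steps 1–3 and 5–16); step 4 is a one-step side branch.

Steps most likely to fail

Step 7 (chloride with inversion at C3). Backside attack at this neopentyl-type carbinol may be outrun by elimination toward C2, by ionisation with a 1,2-shift, or the reaction may stop at the alkoxyphosphonium salt. The fallback uses retention instead of inversion and sets out from aldehyde 5. The allylboration of step 5 is run with the Z reagent neryl pinacolboronate F1 (from commercial neryl acetate under the conditions of step 4) and (R)-TRIP, which should give the C3-epimeric alcohol F2 with the same C4 configuration. Heck coupling with 9 as in step 6 then gives the epimeric hydroxy dienoate F3. SOCl2 converts it into the chlorosulfite F4, which with catalytic TiCl4 should collapse by front-side (SNi) delivery of chloride with retention to give 11, where the route is rejoined.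

Step 9 (key cycloaddition). The aluminium alkoxide of the free C1 alcohol may drain the dienophile by hydride transfer to the complexed aldehyde, aggregate and erode endo control, or make the reaction sluggish because both partners are electron-poor. The fallback keeps the silyl ether through the cycloaddition and sets out from 11. Selective acetal hydrolysis (PPTS, acetone/water) should give the silyloxy trienal F5. The Diels–Alder reaction is then run with Et2AlCl (about 1 equiv) or thermally in toluene, the equatorial silyloxy group steering the same face, to give the adduct F6. NaBH4 in MeOH gives the silyloxy lactone F7, and aqueous HF in MeCN removes the silyl group to give 15, where the route is rejoined.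

Step 12 (axial alcohol at C1). Hydride may instead enter along the axial α path and return the equatorial 1β-alcohol, or over-reduce the lactone. The fallback replaces substrate control by reagent control and sets out from 16. A CBS reduction with (R)-2-methyl-CBS-oxazaborolidine and BH3·SMe2, which treats quaternary C10 as the large and the C2 methylene as the small flank, should give the 1α-alcohol F8. Silylation with TBSOTf and 2,6-lutidine then gives 18, where the route is rejoined.

Further compounds
F1 | step 7 | neryl pinacolboronate, 2-[(2Z)-3,7-dimethylocta-2,6-dienyl]-4,4,5,5-tetramethyl-1,3,2-dioxaborolane | CC(C)=CCC/C(C)=C\CB1OC(C)(C)C(C)(C)O1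
F2 | step 7 | (2E,4R,6S,7S)-4-(tert-butyldimethylsilyloxy)-7-ethenyl-1,1-dimethoxy-3,7,11-trimethyldodeca-2,10-dien-6-ol (C3 epimer of 8) | CC(C)=CCC[C@](C=C)(C)[C@@H](O)C[C@@H](O[Si](C)(C)C(C)(C)C)/C(C)=C/C(OC)OC
F3 | step 7 | methyl (2E,4E,6S,7S,9R,10E)-9-(tert-butyldimethylsilyloxy)-7-hydroxy-12,12-dimethoxy-6,10-dimethyl-6-(4-methylpent-3-enyl)dodeca-2,4,10-trienoate (C3 epimer of 10) | CC(C)=CCC[C@](/C=C/C=C/C(=O)OC)(C)[C@@H](O)C[C@@H](O[Si](C)(C)C(C)(C)C)/C(C)=C/C(OC)OC
F4 | step 7 | chlorosulfite of F3 | CC(C)=CCC[C@](/C=C/C=C/C(=O)OC)(C)[C@@H](OS(=O)Cl)C[C@@H](O[Si](C)(C)C(C)(C)C)/C(C)=C/C(OC)OC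
F5 | step 9 | methyl (2E,4E,6S,7S,9R,10E)-9-(tert-butyldimethylsilyloxy)-7-chloro-6,10-dimethyl-6-(4-methylpent-3-enyl)-12-oxododeca-2,4,10-trienoate | CC(C)=CCC[C@](/C=C/C=C/C(=O)OC)(C)[C@@H](Cl)C[C@@H](O[Si](C)(C)C(C)(C)C)/C(C)=C/C=O
F6 | step 9 | 1β-silyl ether of adduct 13 | CC(C)=CCC[C@]1(C)[C@@H](Cl)C[C@@H](O[Si](C)(C)C(C)(C)C)[C@]2(C)[C@@H](C=O)[C@@H](C(=O)OC)C=C[C@@H]12
F7 | step 9 | 1β-silyl ether of lactone 15 | CC(C)=CCC[C@]1(C)[C@@H](Cl)C[C@@H](O[Si](C)(C)C(C)(C)C)[C@]2(C)[C@H]3COC(=O)[C@H]3C=C[C@@H]12
F8 | step 12 | 1α-hydroxy Δ6 γ-lactone | CC(C)=CCC[C@]1(C)[C@@H](Cl)C[C@H](O)[C@]2(C)[C@H]3COC(=O)[C@H]3C=C[C@@H]12
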